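## Analysis of the target

The target is an 8,3'-neolignan in which the O4'–C7 ether bridge ties C7 and C8 into a 2,3-dihydrobenzofuran. Ring A (C1'–C6') is fused to the five-membered ring O4'–C7–C8–C3'–C4'; it carries a methoxy group at C5' and the (E)-3-hydroxyprop-1-enyl chain at C1'. C7 bears the 3,4,5-trimethoxyphenyl ring and C8 bears the C9 hydroxymethyl arm.

The only stereocentres are C7 (R) and C8 (S). They are adjacent and trans, so the aryl group and the CH2OH arm lie on opposite faces of the five-membered ring. C7 is a benzylic ether carbon next to an electron-rich arene and ionises under acid. Its configuration is therefore correctable, because ring closure or re-closure prefers the trans ring, but the ring is acid-sensitive for the same reason, as is the cinnamyl alcohol at C7'–C9'. The electron-rich arenes are also sensitive to oxidants.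

C8 is a tertiary benzylic C–H centre without a heteroatom. It cannot be corrected later, and it is threatened by elimination towards a C7=C8 stilbene whenever C7 becomes cationic. The difficulty is therefore absolute control of C8, combined with a late and gentle introduction of the allylic alcohol.

The plan rests on one feature. C7 and C8 are neighbouring carbons that each carry exactly one aryl group (C7 the trimethoxyphenyl ring, C8 the ring A carbon C3'), with oxygen on C7 and the C9 oxygen one carbon out from C8. This is the pattern left by adding two aryl groups across a C7=C8 alkene whose C7 carries boron, the boron marking the later oxygen.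

## Retrosynthetic reasoning

**18 ⇒ 17 ⇒ 16 (C7'=C8' and the C9' oxidation level).** The allylic alcohol is the most acid-sensitive group, so it is removed first in the retrosynthesis and installed last in the forward direction. Cutting C7'=C8' leads back to aldehyde 16 through ester 17. The forward steps have to give the E alkene and reduce the ester in a 1,2-sense without touching the benzylic ether.

**16 ⇒ 13 (O4'–C7).** The ring is opened at the ether bond rather than at a C–C bond because C7 ionises easily next to the trimethoxyphenyl ring. The closure is therefore stereoconvergent at C7, and only C8 has to arrive with defined configuration. Alcohol 13 carries a MOM ether on O4', a dimethyl acetal at C1' and a silyl ether on C9, all of which fall under acid. The forward step has to unmask the phenol, ionise C7 and close the trans ring without eliminating towards C8.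

**13 ⇒ 12 (C7–O from C7–B).** The C7 oxygen is traced back to boron. The forward oxidation is stereoretentive and tolerates everything else in the molecule.

**12 ⇒ 11 ⇒ 8 + 10 + 3 (aryl–C7 and C3'–C8).** Both aryl–C(sp3) bonds are cut at once. This is the only pair of cuts that dissolves the whole skeleton into three simple pieces: an alkenyl boronate holding C7–C8–C9, an aryllithium (10) and an aryl bromide (3). In the forward direction 10 adds to boron to give borate 11, and a chiral bisphosphine–palladium catalyst joins 11 and 3. The trimethoxyphenyl group moves from boron to C7 as ring A is delivered to C8. Two C–C bonds and both stereocentres are gained in one catalytic step, with boron left where oxygen is needed. The forward reaction must make the 1,2-shift outrun direct boron-to-palladium transfer, and it must select one alkene face at C8.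

**8 ⇒ 7 + 5, 7 ⇒ 6, 5 ⇒ 4 (the diol on boron).** The commercial pinacol ester 6 already has the C7=C8–C9 unit with the E geometry and the silyl ether. It is not taken into the coupling itself, because a beta-substituted alkenyl borate of a small diol tends to transfer a group directly to palladium. The diol is therefore exchanged for the rigid, hindered cis-diol 5 by way of boronic acid 7. Diol 5 comes from dione 4 by double methyl addition.

**3 ⇒ 2 ⇒ 1, and 10 ⇒ 9.** Ring A is 5-bromovanillin (1), with its substituents already in the right places: Br at C3', OH at C4', OMe at C5' and CHO at C1'. It needs only protection as the MOM ether (2) and the dimethyl acetal (3). Aryllithium 10 is made in the flask from bromide 9 by halogen–metal exchange.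

## Alternatives that were turned down

**Alternative 1: asymmetric Prins reaction of a stilbene.** The disconnection is C8–C9, with temporary C7–O and acetal bonds. In the forward step a confined chiral Brønsted acid activates formaldehyde A2. The (E)-stilbene A1 attacks it through C8, and the C7 cation is captured by a second molecule of A2 to give the trans-4,5-disubstituted 1,3-dioxane A3. Acid would then open the dioxane and close the dihydrofuran to reach 16.

- For it: A1 is made in one or two steps, A2 is the cheapest C9 source, and both centres and both oxygens arise in one catalytic step. On step count to 16 it is as short as the chosen route or shorter.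
- Against it: the reaction type has been developed for simple aryl alkenes. Here two heavily substituted arenes must fit the confined pocket. The C7 cation is long-lived next to the trimethoxyphenyl ring, which invites a stepwise pathway and loss of selectivity. The free aldehyde of ring A competes with A2 for the acid, and the catalyst itself needs a multistep synthesis.
- Comparison: the chosen route is longer but places its risk in a reaction class with a clearer precedent for 1,2-disubstituted alkenes, and its boron atom fixes the site of the C7 oxygen unambiguously.

**Alternative 2: cation cyclisation onto a preformed C8 centre.** The disconnection is O4'–C7 only. Sulfonic acid in an alcohol removes the MOM group of diol A4 and ionises its C7 alcohol, and the phenol closes the trans ring to give bromide A5. A Heck reaction at the bromide would then lead to 17.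

- For it: the closure is the same robust, stereoconvergent step used in the chosen route, so on that point the two are equal. If C8 is set by an auxiliary-controlled aldol, the stereocontrol is more predictable than any catalytic three-component coupling, and A4-type intermediates are easily purified. On reliability of C8 it is the stronger plan.
- Against it: the key step forms no C–C bond and no lasting stereocentre. The whole burden of C8 falls on a longer linear sequence before it (an arylacetic acid, attachment and removal of an auxiliary, reduction), and the aryl bromide must be carried through all of it.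
- Comparison: the chosen route offers convergence from three simple fragments and catalytic control of C8 in the bond-forming step itself, and it keeps the same forgiving ring closure.

**Alternative 3: [4+1] annulation of an ortho-quinone methide with a chiral sulfonium ylide.** The disconnection is C7–C8 plus O4'–C7. A carbonate base releases the ortho-quinone methide from sulfone A6 and the ylide from sulfonium salt A7 (drawn with a C2-symmetric thiolane as one possible chiral sulfide). The ylide carbon adds to C8, and the phenoxide displaces the sulfide at C7 to give the silyl ether A8.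

- For it: the ring and both centres are formed in one base-mediated step. No C7 cation is involved, so elimination towards C8 is not an issue, and the anti betaine leads directly to the trans ring. On mildness of the ring-forming step it is stronger than the chosen route.
- Against it: the quinone methide carries an alkyl-type substituent with hydrogen on C9 and can tautomerise to an ortho-vinylphenol before it is trapped. C8 is set in the conjugate addition, with the controlling sulfide one atom away on C7. The electron-rich benzyl ylide is weakly stabilised, so betaine formation is less reversible and less selective. A stoichiometric chiral sulfide is needed, and both A6 and A7 need several steps.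
- Comparison: the chosen route sets C8 at the metal centre that forms the C3'–C8 bond, with a catalytic chiral source, and leaves C7 self-correcting.

Key step: step 6

Assumption: the sense of induction of the ligand is assigned by analogy; (Sp,Sp)-MandyPhos is written for the enantiomer that places ring A on the Re face of C8 (priorities C9 > C7 > H), and the mirror-image ligand is used if the sense is the opposite.

## Route

Step 1
Reactants: 1 3-bromo-4-hydroxy-5-methoxybenzaldehyde (5-bromovanillin)
Product: 2 3-bromo-5-methoxy-4-(methoxymethoxy)benzaldehyde
Conditions: MOMCl, i-Pr2NEt, CH2Cl2, 0 °C → rt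
Reagents that add atoms: chloromethyl methyl ether, COCCl
Why: O-alkylation of the acidic phenol by the chloromethyl ether (Williamson-type etherification); aldehyde and aryl bromide are inert, and the MOM group later survives the borate, palladium and alkaline peroxide and leaves in the acid step that closes the ring.

Step 2
Reactants: 2 3-bromo-5-methoxy-4-(methoxymethoxy)benzaldehyde
Product: 3 1-bromo-5-(dimethoxymethyl)-3-methoxy-2-(methoxymethoxy)benzene
Conditions: HC(OMe)3, MeOH, p-TsOH·H2O (1 mol %), rt; Et3N quench
Reagents that add atoms: trimethyl orthoformate, COC(OC)OC; methanol, CO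
Why: Acid-catalysed acetalisation driven by the orthoformate as water scavenger; the aldehyde has to be masked before ring A meets a nucleophilic borate and an aryl palladium species, and the low acid loading, room temperature and amine quench are chosen to spare the MOM ether.

Step 3
Reactants: 4 acenaphthylene-1,2-dione (acenaphthoquinone)
Product: 5 (1R,2S)-1,2-dimethyl-1,2-dihydroacenaphthylene-1,2-diol (cis, meso; "mac" diol)
Conditions: AlMe3, toluene, 0 °C → rt; aqueous work-up; recrystallisation
Reagents that add atoms: trimethylaluminium, C[Al](C)C
Why: Double 1,2-addition of methyl to the 1,2-dione; the second methyl is expected to enter anti to the aluminium alkoxide formed first, giving the cis diol, which is purified by crystallisation and is the only isomer that can span boron in step 5.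

Step 4
Reactants: 6 (E)-tert-butyldimethyl{[3-(4,4,5,5-tetramethyl-1,3,2-dioxaborolan-2-yl)prop-2-en-1-yl]oxy}silane
Product: 7 (E)-{3-[(tert-butyldimethylsilyl)oxy]prop-1-en-1-yl}boronic acid
Conditions: NaIO4, NH4OAc, acetone–H2O, rt
Reagents that add atoms: water, O
Why: Oxidative deprotection of a pinacol boronate: periodate cleaves the pinacol released in the hydrolysis equilibrium to acetone and so pulls the ester over to the boronic acid, while the E alkene and the silyl ether are untouched near neutral pH.

Step 5
Reactants: 7 (E)-{3-[(tert-butyldimethylsilyl)oxy]prop-1-en-1-yl}boronic acid; 5 (1R,2S)-1,2-dimethyl-1,2-dihydroacenaphthylene-1,2-diol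
Product: 8 cyclic boronate of 7 with diol 5 [(E)-alkenyl B(mac) ester]
Conditions: toluene, rt → 40 °C, azeotropic removal of H2O under reduced pressure
Reagents that add atoms: none
Why: Condensation of a boronic acid with a cis-1,2-diol to the five-membered cyclic boronate, driven by removal of water; the alkene geometry is not touched.

Step 6
Reactants: 9 5-bromo-1,2,3-trimethoxybenzene; 8 (E)-alkenyl B(mac) ester; 3 1-bromo-5-(dimethoxymethyl)-3-methoxy-2-(methoxymethoxy)benzene
Product: 12 (1R,2S)-3-[(tert-butyldimethylsilyl)oxy]-2-[5-(dimethoxymethyl)-3-methoxy-2-(methoxymethoxy)phenyl]-1-(3,4,5-trimethoxyphenyl)propylboronic acid ester of diol 5, via 3,4,5-trimethoxyphenyllithium 10 (not isolated), via lithium alkenyl(aryl)borate complex 11 (not isolated)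
Conditions: n-BuLi, THF, −78 °C; 8, −78 °C → rt; then 3, Pd(OAc)2 (3 mol %), (Sp,Sp)-MandyPhos (3.6 mol %), KOTf, THF, 60 °C
Reagents that add atoms: none
Why: Bromine–lithium exchange gives 10 without forming a lithium halide, and 10 adds to boron of 8 to give the four-coordinate borate 11 (either configuration at boron). Oxidative addition of 3 to zerovalent palladium gives an aryl species of divalent palladium which, once triflate has taken the place of bromide, binds the C7=C8 alkene of 11 and triggers a 1,2-shift of the trimethoxyphenyl group from boron to C7 anti to palladium, which ends up on C8; reductive elimination then forms C3'–C8 with retention. The closest known reaction type is the palladium-catalysed enantioselective conjunctive cross-coupling of alkenylboron ate complexes with aryl electrophiles, which includes beta-substituted alkenyl boronates of hindered diols. No ring is closed. C8 (S) is controlled by the chiral bisphosphine, which selects the alkene face so that ring A arrives on the Re face of C8. C7 (R) follows from the anti relationship between the migrating group and palladium across the E alkene, that is a net anti addition of the two aryl groups. The step needs the metallate shift to outrun direct boron-to-palladium transfer (Suzuki–Miyaura pathway), which the rigid, hindered diol 5 on boron, the exchange of bromide for triflate at palladium and the electron-rich migrating group should secure. Acetal, MOM ether and silyl ether are inert to these conditions.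

Step 7
Reactants: 12 secondary benzylic B(mac) boronate
Product: 13 (1R,2S)-3-[(tert-butyldimethylsilyl)oxy]-2-[5-(dimethoxymethyl)-3-methoxy-2-(methoxymethoxy)phenyl]-1-(3,4,5-trimethoxyphenyl)propan-1-ol
Conditions: NaOH (aq.), H2O2 (30 %), THF, 0 °C → rt
Reagents that add atoms: hydrogen peroxide, OO
Why: Oxidation of the C–B bond by hydroperoxide through a 1,2-shift of C7 from boron to oxygen with retention; acetal, MOM ether and the primary silyl ether tolerate cold aqueous base, and diol 5 is released for recovery.

Step 8
Reactants: 13 (1R,2S)-configured protected alcohol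
Product: 16 (2R,3S)-3-(hydroxymethyl)-7-methoxy-2-(3,4,5-trimethoxyphenyl)-2,3-dihydro-1-benzofuran-5-carbaldehyde, via phenol diol acetal 14 (not isolated), via cyclised dimethyl acetal 15 (not isolated)
Conditions: p-TsOH·H2O, MeOH, 45 °C; then H2O–THF, rt
Reagents that add atoms: water, O
Why: Acid cascade: methanolysis removes the silyl and MOM groups (14), the trimethoxybenzylic alcohol ionises, and the ortho phenol captures the C7 cation in a 5-exo closure (15), trans because the aryl group and the CH2OH arm avoid each other and any cis ring can re-ionise; C8 is not involved, the aldehyde stays masked during closure so that the phenol remains electron-rich, and water then hydrolyses the acetal.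

Step 9
Reactants: 16 (2R,3S)-aldehyde
Product: 17 methyl (E)-3-[(2R,3S)-3-(hydroxymethyl)-7-methoxy-2-(3,4,5-trimethoxyphenyl)-2,3-dihydro-1-benzofuran-5-yl]prop-2-enoate
Conditions: Ph3P=CHCO2Me, toluene, 80 °C
Reagents that add atoms: methyl (triphenylphosphoranylidene)acetate, COC(=O)C=P(c1ccccc1)(c1ccccc1)c1ccccc1
Why: Wittig reaction with a stabilised ylide, which should give the E alkene; the free primary alcohol and the benzylic ether are unaffected under these neutral conditions.

Step 10
Reactants: 17 (E)-acrylate ester
Product: 18 (−)-(7R,8S,7'E)-3,4,5,5'-tetramethoxy-4',7-epoxy-8,3'-neolign-7'-ene-9,9'-diol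
Conditions: i-Bu2AlH (DIBAL-H, excess), CH2Cl2, −78 → −20 °C; aq. KNaC4H4O6 work-up
Reagents that add atoms: none
Why: 1,2-Reduction of the unsaturated ester to the allylic alcohol by the aluminium hydride without touching the alkene; the excess covers the free hydroxyl, and the neutral tartrate work-up avoids acid that would ionise the cinnamyl alcohol or C7.

## Compound list

1 | 3-bromo-4-hydroxy-5-methoxybenzaldehyde (5-bromovanillin) | COc1cc(C=O)cc(Br)c1O | starting material
2 | 3-bromo-5-methoxy-4-(methoxymethoxy)benzaldehyde | COCOc1c(Br)cc(C=O)cc1OC | intermediate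
3 | 1-bromo-5-(dimethoxymethyl)-3-methoxy-2-(methoxymethoxy)benzene | COCOc1c(Br)cc(C(OC)OC)cc1OC | intermediate
4 | acenaphthylene-1,2-dione | O=C1C(=O)c2cccc3cccc1c23 | starting material
5 | (1R,2S)-1,2-dimethyl-1,2-dihydroacenaphthylene-1,2-diol (cis, meso) | C[C@@]1(O)c2cccc3cccc(c23)[C@]1(C)O | intermediate
6 | (E)-tert-butyldimethyl{[3-(4,4,5,5-tetramethyl-1,3,2-dioxaborolan-2-yl)prop-2-en-1-yl]oxy}silane | CC(C)(C)[Si](C)(C)OC/C=C/B1OC(C)(C)C(C)(C)O1 | starting material
7 | (E)-{3-[(tert-butyldimethylsilyl)oxy]prop-1-en-1-yl}boronic acid | CC(C)(C)[Si](C)(C)OC/C=C/B(O)O | intermediate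
8 | cyclic boronate of 7 with diol 5, (E)-alkenyl B(mac) ester | CC(C)(C)[Si](C)(C)OC/C=C/B1O[C@]2(C)c3cccc4cccc(c34)[C@]2(C)O1 | intermediate
9 | 5-bromo-1,2,3-trimethoxybenzene | COc1cc(Br)cc(OC)c1OC | starting material
10 | 3,4,5-trimethoxyphenyllithium | [Li]c1cc(OC)c(OC)c(OC)c1 | intermediate (not isolated)
11 | lithium [(E)-3-(tert-butyldimethylsilyloxy)prop-1-enyl](3,4,5-trimethoxyphenyl)borate of diol 5 (boron configuration unspecified) | [Li+].CC(C)(C)[Si](C)(C)OC/C=C/[B-]1(c2cc(OC)c(OC)c(OC)c2)O[C@]3(C)c4cccc5cccc(c45)[C@]3(C)O1 | intermediate (not isolated)
12 | (1R,2S)-3-[(tert-butyldimethylsilyl)oxy]-2-[5-(dimethoxymethyl)-3-methoxy-2-(methoxymethoxy)phenyl]-1-(3,4,5-trimethoxyphenyl)propylboronic acid ester of diol 5 | COc1cc([C@H](B2O[C@]3(C)c4cccc5cccc(c45)[C@]3(C)O2)[C@H](CO[Si](C)(C)C(C)(C)C)c6cc(C(OC)OC)cc(OC)c6OCOC)cc(OC)c1OC | intermediate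
13 | (1R,2S)-3-[(tert-butyldimethylsilyl)oxy]-2-[5-(dimethoxymethyl)-3-methoxy-2-(methoxymethoxy)phenyl]-1-(3,4,5-trimethoxyphenyl)propan-1-ol | COc1cc([C@H](O)[C@H](CO[Si](C)(C)C(C)(C)C)c2cc(C(OC)OC)cc(OC)c2OCOC)cc(OC)c1OC | intermediate
14 | (1R,2S)-2-[5-(dimethoxymethyl)-2-hydroxy-3-methoxyphenyl]-1-(3,4,5-trimethoxyphenyl)propane-1,3-diol | COc1cc([C@H](O)[C@H](CO)c2cc(C(OC)OC)cc(OC)c2O)cc(OC)c1OC | intermediate (not isolated)
15 | [(2R,3S)-5-(dimethoxymethyl)-7-methoxy-2-(3,4,5-trimethoxyphenyl)-2,3-dihydro-1-benzofuran-3-yl]methanol | COc1cc([C@@H]2Oc3c(OC)cc(C(OC)OC)cc3[C@H]2CO)cc(OC)c1OC | intermediate (not isolated)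
16 | (2R,3S)-3-(hydroxymethyl)-7-methoxy-2-(3,4,5-trimethoxyphenyl)-2,3-dihydro-1-benzofuran-5-carbaldehyde | COc1cc([C@@H]2Oc3c(OC)cc(C=O)cc3[C@H]2CO)cc(OC)c1OC | intermediate
17 | methyl (E)-3-[(2R,3S)-3-(hydroxymethyl)-7-methoxy-2-(3,4,5-trimethoxyphenyl)-2,3-dihydro-1-benzofuran-5-yl]prop-2-enoate | COc1cc([C@@H]2Oc3c(OC)cc(/C=C/C(=O)OC)cc3[C@H]2CO)cc(OC)c1OC | intermediate
18 | (−)-(7R,8S,7'E)-3,4,5,5'-tetramethoxy-4',7-epoxy-8,3'-neolign-7'-ene-9,9'-diol | COc1cc([C@@H]2Oc3c(OC)cc(/C=C/CO)cc3[C@H]2CO)cc(OC)c1OC | target

## Step count and least certain steps

Total step count: 10. Longest linear sequence: 7 steps (steps 1, 2, 6, 7, 8, 9, 10; the branch through steps 4 and 5 is equally long).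

**Step 6 (key step).** Most likely to go wrong is direct transfer of the alkenyl or aryl group from boron to palladium (Suzuki–Miyaura pathway) outrunning the metallate shift. The beta-substituted alkene binds palladium poorly, and the aryl palladium species from 3 is hindered by its ortho MOM ether. Bromide can also hold palladium in a neutral, less electrophilic form, and face selection at C8 may be incomplete with an ortho-substituted aryl group.

Fallback, setting out from 3 and coming back at 16: palladium-catalysed alpha-arylation of commercial 1-(3,4,5-trimethoxyphenyl)ethanone with 3 (Pd(OAc)2, Xantphos, NaOt-Bu, toluene) would give the deoxybenzoin 2-[5-(dimethoxymethyl)-3-methoxy-2-(methoxymethoxy)phenyl]-1-(3,4,5-trimethoxyphenyl)ethan-1-one F1. Base-catalysed hydroxymethylation with formaldehyde (K2CO3) would give the racemic, configurationally labile ketone 2-[5-(dimethoxymethyl)-3-methoxy-2-(methoxymethoxy)phenyl]-3-hydroxy-1-(3,4,5-trimethoxyphenyl)propan-1-one F2. Asymmetric transfer hydrogenation with dynamic kinetic resolution (RuCl(p-cymene)[(S,S)-TsDPEN], HCO2H–Et3N) should then fix C8 through the rapidly racemising alpha-aryl ketone and give (1S,2S)-2-[5-(dimethoxymethyl)-3-methoxy-2-(methoxymethoxy)phenyl]-1-(3,4,5-trimethoxyphenyl)propane-1,3-diol F3. The C1 configuration is irrelevant. Under the conditions of step 8, F3 loses the MOM group to give (1S,2S)-2-[5-(dimethoxymethyl)-2-hydroxy-3-methoxyphenyl]-1-(3,4,5-trimethoxyphenyl)propane-1,3-diol F4, which ionises at C7 and closes to 15 and then 16.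

**Step 8.** Most likely to go wrong is erosion of C8 by elimination of the C7 cation towards the C7=C8 alkene and re-protonation, or fragmentation of the free 1,3-diol cation with loss of the C9 carbon. Both compete if MOM cleavage is slower than ionisation. Capture of the cation by methanol can also stall the closure.

Fallback, setting out from 13 and coming back at 16: the order of events is changed. Ring closure is run first on the fully protected substrate with BF3·OEt2 in CH2Cl2 at −78 °C. The MOM-bearing oxygen (or the phenol released from it) captures the cation while C9 stays silylated, and aqueous work-up frees the aldehyde to give (2R,3S)-3-{[(tert-butyldimethylsilyl)oxy]methyl}-7-methoxy-2-(3,4,5-trimethoxyphenyl)-2,3-dihydro-1-benzofuran-5-carbaldehyde F5. Fluoride (TBAF, THF, 0 °C) then removes the silyl group under non-acidic conditions to give 16.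

**Step 4.** Most likely to go wrong is loss of the alkenylboronic acid during cleavage or isolation, by protodeboronation, oligomerisation to anhydrides that condense sluggishly, or incomplete removal of pinacol.

Fallback, setting out from 5 and coming back at 8: commercial tert-butyldimethyl(prop-2-yn-1-yloxy)silane is hydroborated with Cy2BH (THF, 0 °C → rt; syn, anti-Markovnikov) to give (E)-{3-[(tert-butyldimethylsilyl)oxy]prop-1-en-1-yl}dicyclohexylborane F6. Me3NO oxidises the two boron–cyclohexyl bonds selectively to give dicyclohexyl (E)-{3-[(tert-butyldimethylsilyl)oxy]prop-1-en-1-yl}boronate F7. Addition of 5 in the same flask exchanges the cyclohexyloxy groups and gives 8, so no free boronic acid is handled.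

**Step 2.** Most likely to go wrong is loss of the MOM group by acid-catalysed exchange with methanol, since aryl MOM ethers of electron-poor phenols are the more labile ones.

Fallback, setting out from 1 and coming back at 3: the free phenol 1 is acetalised first (HC(OMe)3, MeOH, catalytic acid) to 2-bromo-4-(dimethoxymethyl)-6-methoxyphenol F8. The MOM group is then put on under basic conditions (NaH, MOMCl, THF, 0 °C) to give 3, so that the MOM ether never meets acid.

## Further compounds

F1 | step 6 | 2-[5-(dimethoxymethyl)-3-methoxy-2-(methoxymethoxy)phenyl]-1-(3,4,5-trimethoxyphenyl)ethan-1-one | COCOc1c(CC(=O)c2cc(OC)c(OC)c(OC)c2)cc(C(OC)OC)cc1OC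
F2 | step 6 | 2-[5-(dimethoxymethyl)-3-methoxy-2-(methoxymethoxy)phenyl]-3-hydroxy-1-(3,4,5-trimethoxyphenyl)propan-1-one (racemic) | COCOc1c(C(CO)C(=O)c2cc(OC)c(OC)c(OC)c2)cc(C(OC)OC)cc1OC
F3 | step 6 | (1S,2S)-2-[5-(dimethoxymethyl)-3-methoxy-2-(methoxymethoxy)phenyl]-1-(3,4,5-trimethoxyphenyl)propane-1,3-diol | COc1cc([C@@H](O)[C@H](CO)c2cc(C(OC)OC)cc(OC)c2OCOC)cc(OC)c1OC
F4 | step 6 | (1S,2S)-2-[5-(dimethoxymethyl)-2-hydroxy-3-methoxyphenyl]-1-(3,4,5-trimethoxyphenyl)propane-1,3-diol | COc1cc([C@@H](O)[C@H](CO)c2cc(C(OC)OC)cc(OC)c2O)cc(OC)c1OC
F5 | step 8 | (2R,3S)-3-{[(tert-butyldimethylsilyl)oxy]methyl}-7-methoxy-2-(3,4,5-trimethoxyphenyl)-2,3-dihydro-1-benzofuran-5-carbaldehyde | COc1cc([C@@H]2Oc3c(OC)cc(C=O)cc3[C@H]2CO[Si](C)(C)C(C)(C)C)cc(OC)c1OC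
F6 | step 4 | (E)-{3-[(tert-butyldimethylsilyl)oxy]prop-1-en-1-yl}dicyclohexylborane | CC(C)(C)[Si](C)(C)OC/C=C/B(C1CCCCC1)C1CCCCC1
F7 | step 4 | dicyclohexyl (E)-{3-[(tert-butyldimethylsilyl)oxy]prop-1-en-1-yl}boronate | CC(C)(C)[Si](C)(C)OC/C=C/B(OC1CCCCC1)OC1CCCCC1
F8 | step 2 | 2-bromo-4-(dimethoxymethyl)-6-methoxyphenol | COc1cc(C(OC)OC)cc(Br)c1O
A1 | alternative 1 | 4-formyl-2-methoxy-6-[(E)-2-(3,4,5-trimethoxyphenyl)ethenyl]phenyl acetate | COc1cc(/C=C/c2cc(C=O)cc(OC)c2OC(C)=O)cc(OC)c1OC
A2 | alternative 1 | formaldehyde | C=O
A3 | alternative 1 | 4-formyl-2-methoxy-6-[trans-4-(3,4,5-trimethoxyphenyl)-1,3-dioxan-5-yl]phenyl acetate | COc1cc([C@H]2OCOC[C@@H]2c3cc(C=O)cc(OC)c3OC(C)=O)cc(OC)c1OC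
A4 | alternative 2 | (2S)-2-[5-bromo-3-methoxy-2-(methoxymethoxy)phenyl]-1-(3,4,5-trimethoxyphenyl)propane-1,3-diol (C1 either configuration) | COc1cc(C(O)[C@H](CO)c2cc(Br)cc(OC)c2OCOC)cc(OC)c1OC
A5 | alternative 2 | [(2R,3S)-5-bromo-7-methoxy-2-(3,4,5-trimethoxyphenyl)-2,3-dihydrobenzofuran-3-yl]methanol | COc1cc([C@@H]2Oc3c(OC)cc(Br)cc3[C@H]2CO)cc(OC)c1OC
A6 | alternative 3 | 4-bromo-2-{2-[(tert-butyldimethylsilyl)oxy]-1-(4-methylbenzenesulfonyl)ethyl}-6-methoxyphenol | COc1cc(Br)cc(C(CO[Si](C)(C)C(C)(C)C)S(=O)(=O)c2ccc(C)cc2)c1O
A7 | alternative 3 | (2R,5R)-2,5-dimethyl-1-(3,4,5-trimethoxybenzyl)thiolan-1-ium bromide | C[C@@H]1CC[C@@H](C)[S+]1Cc1cc(OC)c(OC)c(OC)c1.[Br-]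
A8 | alternative 3 | {[(2R,3S)-5-bromo-7-methoxy-2-(3,4,5-trimethoxyphenyl)-2,3-dihydrobenzofuran-3-yl]methoxy}(tert-butyl)dimethylsilane | COc1cc([C@@H]2Oc3c(OC)cc(Br)cc3[C@H]2CO[Si](C)(C)C(C)(C)C)cc(OC)c1OC
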